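Two questions are asked of this flask, and behind them stands a decision for the next run: if you want more target, do you charge more acid or wait longer?

| flask | solid substrate | acid | remark | time |
|---|---|---|---|---|
| beta | 0.10 M | 0.050 mM | run made earlier |  |
| epsilon | 0.10 M | 0.20 mM | run made earlier |  |
| zeta | 0.15 M | 0.10 mM | run made earlier |  |
| flask | 0.10 M | 0.100 mM |  | 20 h |

| run | time / h | solid substrate / % | target / % |
|---|---|---|---|
| beta | 1.00 | 97.5 | 0.5 |
| beta | 3.00 | 92.8 | 0.7 |
| beta | 6.00 | 88.3 | 4.7 |
| beta | 8.00 | 83.8 | 4.8 |
| beta | 12.0 | 73.6 | 9.9 |
| epsilon | 2.50 | 95.0 | 1.0 |
| epsilon | 5.00 | 87.5 | 3.2 |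
| epsilon | 8.00 | 81.3 | 7.6 |
| epsilon | 10.0 | 78.7 | 12.4 |
| epsilon | 12.0 | 75.1 | 15.6 |
| zeta | 1.00 | 98.1 | 0.7 |
| zeta | 3.00 | 95.0 | 1.3 |
| zeta | 6.00 | 89.2 | 1.8 |
| zeta | 8.00 | 89.9 | 3.3 |
| zeta | 12.0 | 82.1 | 8.2 |

(scatter of a reading: 1 percentage point)

* part of the solid substrate that has reacted (what has only dissolved counts as not reacted) at 20 h
* pH of the solution at 20 h

- acid is the free proton; pH is minus the decimal logarithm of its molar concentration
- solid substrate is a solid; its amount is given per volume of the solution
- at the start none of the solid substrate is in solution
- what has only dissolved of solid substrate counts as not reacted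

Each charge is partly solid and partly target, and the rest has dissolved without reacting. At the last readings, 12.0 h, that rest is 16.5% in the beta run and 9.30% in the epsilon run. Your flask's acid is the geometric mean of their charges, so I take the geometric mean of these readings, 12.4%, as the standing pool: the dissolved share of the charge once target forms about as fast as solid leaves, the steady-state approximation.

Carrying the pace of those two runs on to 20 h, 42.8% of the charge leaves the solid. Subtract the pool, and I commit to 30.4% reacted. The readings show no pH, so I reckon none.

Now the decision. Between those runs, 4.00 times the acid multiplies the pool by 0.564. The same step from your flask, to 0.400 mM, leaves 6.98% and gains 5.4 percentage points, which the same pace of solid supplies in 2.52 h. I would wait.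

The forecast says 43% and pH 4, holding that the “loss of substrate is roughly linear in time”, as my own carried pace does too; its yield stands 13 points above mine, close to the 12.4% that I subtracted.

The flask gives 26.9% reacted and pH 3.78.

    starting material + acid → weak acid + acid + target (k = 710 /M/h)
    weak acid ⇌ conjugate base + acid, settled at all times (K = 5.00 × 10⁻⁶ M)
    starting material → weak acid + target (k = 0.0226 /h)
    solid substrate ⇌ starting material, rate k4*(cs4 - [starting material]) while solid is left; crystals form when [starting material] > cs4 (solubility = 0.0680 M, k = 0.0350 /h)
    weak acid → by-product carried off (k = 0.882 /h)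

At 20.0 h the flask makes starting material 1.02 times as fast as it uses it up, each step taken net, and the pool stands at 13.4% against my 12.4%, while 40.4% has left the solid against my 42.8%. The neighbour flask with 4.0 × 10⁻⁴ M of acid holds 6.58% of starting material against my 6.98%, and its 37.0% reacted lies 10 points above this flask against my 5.4 points, with 43.6% gone from the solid.

Readings and results were generated by integration with constants of no real substance; scatter was added.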